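## The problem

Artoindonesianin R (13) is a 3-prenylflavone. Ring A, a benzene ring with hydroxyls at C5 and C7, is fused through C4a and C8a to the pyran-4-one ring C, which carries a 3-methylbut-2-enyl group on C3 and ring B, a 5-hydroxy-2,4-dimethoxyphenyl group, on C2. The molecule has no stereocentre, so the difficulty is connectivity and chemoselectivity; any stereocentre met on the way is transient and controls nothing. Of the five phenolic oxygens, three must end free and two as methyl ethers, and the one free hydroxyl of ring B (C5') has to be distinguished from its methylated neighbours at C2' and C4'. The trisubstituted prenyl olefin is easily protonated and is reduced over metal catalysts, which excludes hydrogenolysis, strong Lewis acids and hot mineral acid late in the route; ring B, once unmasked, is a para-methoxyphenol and oxidises readily in base. C3 is a fully substituted sp2 carbon between the C4 carbonyl and the ortho-methoxylated ring B, so the prenyl group is better brought in before ring C closes than attached to a finished flavone. The enabling feature is that ring A has the phloroglucinol pattern, a threefold-symmetric triphenol in which any C–H/C–OH pair can supply C4a, C8a and O1. The remaining ring-C atoms C2, C3 and C4 then sit at the oxidation levels of the ketone carbon, the α-carbon and the ester carbon of an α-prenyl aroylacetate.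

## Retrosynthesis

**13 from 12.** The last cut is the O–acyl bond at C5', leading back to the pivalate 12. Only this phenol needs a mask: left free, it would be acylated or alkylated in the chain-building steps and would compete for the acylating species in the ring-forming step. A benzyl ether would need hydrogenolysis (fatal to the prenyl group), acetal or silyl ethers would not survive a Lewis acid and a hot phenolic melt, and an acetate transfers too easily. The hindered pivalate tolerates all of these and is removed by mild methanolysis, which leaves the olefin, the methyl ethers and the flavone untouched.

**12 from 8 and 9.** Ring C is opened at C4a–C4 and O1–C2. This gives phloroglucinol (9), which needs no protection and has no regiochemical ambiguity, and the α-prenyl β-ketoester 8, which already holds ring B, C2, C3, C4 and the side chain. The neighbouring cut (C2–C3 and O1–C2, an aroyl transfer onto a protected 2-hydroxyaryl ketone) would require protecting and deprotecting ring A and a separate prenylation. A C3–prenyl cut on a finished flavone would require functionalising the most hindered position of the nucleus. The forward reaction must acylate a ring carbon of 9 with the ester carbon of 8 and condense the adjacent hydroxyl with the ketone, giving a chromone and not a coumarin, without destroying the olefin or the pivalate.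

**8 from 6 and 7.** The bond between the α-carbon and the allylic CH2 is cut, giving the unsubstituted aroylacetate 6 and prenyl bromide (7). The doubly activated methylene is the natural nucleophile, and placing the prenyl group here turns the hardest substituent of the target into a routine enolate alkylation. The forward step must stop at mono-C-alkylation under a base mild enough for the aryl pivalate.

**6 from 4 and 5.** The aryl–carbonyl bond is cut, giving 2,4-dimethoxyphenyl pivalate (4) and ethyl malonyl chloride (5). Against the alternative of acetylation followed by carbethoxylation with strong base, this brings the whole three-carbon unit in one step and avoids an enolate that could attack the pivalate. The forward acylation must go to the one ring position that is ortho to one methoxy group and para to the other, which places the pivaloyloxy group at what becomes C5'.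

**4 from 3 and 1.** The pivalate comes from 2,4-dimethoxyphenol (3), and 3 from 2,4-dimethoxybenzaldehyde (1) by replacing the formyl carbon with oxygen. The three oxygens of ring B are thus differentiated by origin: two arrive as methyl ethers in a cheap building block and the third is created as the only free phenol, so no selective methylation or demethylation is ever needed.

## Roads not taken

**Alternative 1: aryne insertion into an α-prenylcinnamic acid.**
- Cut: C8a–O1, C4a–C4 and O1–C2. Ring A would come from the silylaryl triflate A2 and the rest from the acid A3.
- Key step: CsF releases the aryne from A2. The carboxylate of A3 adds to the aryne carbon remote from the flanking acetal oxygen, and the aryl anion, now ortho to that oxygen, attacks the acyl carbon. The resulting ortho-hydroxyaryl enone closes by oxa-Michael addition to the trans-flavanone A1.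
- Merits: it runs near room temperature, so the prenyl group is never heated; in this respect it is better than the chosen plan. The inductive bias of the alkoxy aryne supports the required regiochemistry.
- Weak points: A1 is at the flavanone oxidation level, so a dehydrogenation is needed in the presence of an allylic side chain and two electron-rich rings, and the two stereocentres just formed are discarded. Three acetal protecting groups must be removed with acid next to the prenyl olefin. A2 needs a multistep synthesis from a phloroglucinol derivative and A3 a stereodefined trisubstituted acrylic acid.
- Comparison: the chosen plan accepts a much harsher single step in exchange for the correct oxidation level directly, one protecting group instead of three, and roughly half the operations.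

**Alternative 2: ring B by Moore rearrangement of a squarate adduct.**
- Cut: the C1'–C2' bond of ring B, which is built from a four-membered ring and an alkyne attached to C2 of a finished chromone.
- Key step: heating the alkynyl hydroxycyclobutenone A5 in toluene opens it to an enynyl ketene, and the ketene carbon bonds to the far alkyne carbon, giving the quinone A4.
- Merits: the 2',4',5'-oxygenation of ring B is set by construction, and the step runs near 110 °C, well below the chosen fusion.
- Weak points: A4 must be reduced to the hydroquinone and methylated only at C2'. That hydroxyl is the more hindered one, flanked by ring C, so the natural selectivity points to the wrong oxygen. A free 2'-hydroxyl is also placed to add across the 3-prenyl olefin. A5 presupposes a complete prenylated ring-A/ring-C chromone with a terminal alkyne at C2, whose acetylide would have to be formed beside an electrophilic chromone. The route therefore does not address ring C and the prenyl group, which are the real difficulty.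
- Comparison: the chosen plan buys ring B fully oxygenated and spends its key step on ring C; it is far shorter.

**Alternative 3: three-component carbonylative assembly of ring C.**
- Cut: C4a–C4, C3–C4 and O1–C2, with C4 coming from carbon monoxide.
- Key step: PdCl2(PPh3)2 under CO in diethylamine. Oxidative addition of the iodophenol A7 to zerovalent palladium, CO insertion and coupling with the arylacetylene A8 give an ortho-hydroxyaryl ynone, which cyclises in the amine to the flavone A6.
- Merits: it is catalytic and mild, delivers the flavone oxidation level directly, has no chromone/coumarin ambiguity, and is modular. For a series of ring-B analogues it would be the better platform.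
- Weak points: a terminal alkyne can only give C3–H, so the prenyl group must be added to A6 afterwards. That means halogenating or metalating C3 in competition with the electron-rich C6, C8 and ring-B positions, followed by an allylic coupling that must give prenyl and not reverse-prenyl. Five-membered (aurone) closure is a known competitor of the annulation. A7 and A8 each need several steps, and three acetals must finally be cleaved with acid beside the olefin.
- Comparison: the chosen plan installs the prenyl group by enolate alkylation before ring closure, needs no transition metal, and is several steps shorter. Its cost is the thermal severity of the fusion.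

Key step: step 5

Remark on the chemistry: 13 is achiral. Compounds 8, 11 and F1 each carry one configurationally labile stereocentre; they are handled as racemates and drawn as one enantiomer.

## Route

Step 1
Reactants: 1 2,4-dimethoxybenzaldehyde
Product: 3 2,4-dimethoxyphenol, via 2,4-dimethoxyphenyl formate 2 (not isolated)
Conditions: 30% aq. H2O2, cat. H2SO4, MeOH, rt
Reagents that add atoms: hydrogen peroxide, OO
Why: Acid-catalysed Dakin (Baeyer–Villiger-type) oxidation: the peroxide adduct of the aldehyde rearranges by aryl migration, which the ortho and para methoxy groups strongly favour, and formate 2 is methanolysed in the same flask to phenol 3.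

Step 2
Reactants: 3 2,4-dimethoxyphenol
Product: 4 2,4-dimethoxyphenyl pivalate
Conditions: PivCl, Et3N, cat. DMAP, CH2Cl2, 0 °C to rt
Reagents that add atoms: pivaloyl chloride, CC(C)(C)C(Cl)=O
Why: DMAP-catalysed O-acylation of a phenol; the hindered ester is chosen because it should withstand the Lewis acid of step 3, the carbonate of step 4 and the heat of step 5, yet yield to methanolysis.

Step 3
Reactants: 4 2,4-dimethoxyphenyl pivalate; 5 ethyl malonyl chloride
Product: 6 ethyl 3-[2,4-dimethoxy-5-(pivaloyloxy)phenyl]-3-oxopropanoate
Conditions: AlCl3, CH2Cl2, 0 °C; ice/dilute HCl quench
Reagents that add atoms: none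
Why: Friedel–Crafts acylation at C5 of 4, the only position ortho to one methoxy group and para to the other (C3 is flanked on both sides, C6 is meta to both donors); low temperature and a cold quench should spare the ortho-methoxy group and the pivalate.

Step 4
Reactants: 6 ethyl 3-[2,4-dimethoxy-5-(pivaloyloxy)phenyl]-3-oxopropanoate; 7 prenyl bromide
Product: 8 racemic ethyl 2-[2,4-dimethoxy-5-(pivaloyloxy)benzoyl]-5-methylhex-4-enoate
Conditions: K2CO3, acetone, rt to 50 °C, slight deficit of 7
Reagents that add atoms: none
Why: SN2 C-alkylation of the stabilised β-ketoester enolate by a soft allylic bromide; carbonate in acetone is too weak to touch the aryl pivalate or the ethyl ester, and the new α-stereocentre forms as a racemate that is erased in step 5.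

Step 5
Reactants: 8 racemic ethyl 2-[2,4-dimethoxy-5-(pivaloyloxy)benzoyl]-5-methylhex-4-enoate; 9 phloroglucinol
Product: 12 artoindonesianin R 5'-O-pivalate, via aroylketene 10 (not isolated), via 2-acylphloroglucinol diketone 11 (not isolated)
Conditions: neat, no catalyst, microwave, 240 °C, a few minutes, Ar, vented to release EtOH and H2O
Reagents that add atoms: none
Why: Mentzer thermal chromone synthesis, whose closest known form is the catalyst-free fusion of phloroglucinol with ethyl aroylacetates and their α-alkyl homologues to 5,7-dihydroxyflavones. On heating, 8 loses ethanol through its enol to give aroylketene 10, and phloroglucinol, the most carbon-nucleophilic phenol and partly a keto tautomer in the melt, adds through a ring carbon to the ketene carbon (bond C4a–C4) to give diketone 11. Any O-acylation should be reversible, because an aryl β-ketoester returns to the ketene even more readily than 8, so material drains toward C-acylation. An ortho hydroxyl of 11 then adds to the ring-B ketone in a 6-exo-trig closure (bond O1–C2), and loss of water aromatises the pyranone and makes the sequence irreversible. The three C–H positions of 9 are equivalent, so ring A poses no regiochemical question and its hydroxyls need no protection; no stereocentre is created and the α-centre of 8 becomes the sp2 carbon C3. The selectivity needed is chromone over coumarin: without acid the doubly methoxy-donated aryl ketone is a poor electrophile while the ketene carbon is a very strong one, so the ring carbon bonds to the former ester carbon. Rapid microwave heating limits the exposure of the prenyl olefin and the pivalate to the hot phenolic melt to minutes.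

Step 6
Reactants: 12 artoindonesianin R 5'-O-pivalate
Product: 13 artoindonesianin R
Conditions: K2CO3, degassed MeOH, rt, Ar; then dilute aq. HCl
Reagents that add atoms: none
Why: Base-mediated methanolysis (transesterification) of an aryl ester with the ring-B phenoxide as leaving group; methyl ethers, prenyl olefin and flavone nucleus are inert to carbonate in methanol, and exclusion of air protects the electron-rich phenoxide.

## Compound list

1 | 2,4-dimethoxybenzaldehyde | COc1ccc(C=O)c(OC)c1 | starting material
2 | 2,4-dimethoxyphenyl formate | COc1ccc(OC=O)c(OC)c1 | intermediate (not isolated)
3 | 2,4-dimethoxyphenol | COc1ccc(O)c(OC)c1 | intermediate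
4 | 2,4-dimethoxyphenyl pivalate (2,2-dimethylpropanoate) | COc1ccc(OC(=O)C(C)(C)C)c(OC)c1 | intermediate
5 | ethyl malonyl chloride (ethyl 3-chloro-3-oxopropanoate) | CCOC(=O)CC(=O)Cl | starting material
6 | ethyl 3-[2,4-dimethoxy-5-(pivaloyloxy)phenyl]-3-oxopropanoate | CCOC(=O)CC(=O)c1cc(OC(=O)C(C)(C)C)c(OC)cc1OC | intermediate
7 | prenyl bromide (1-bromo-3-methylbut-2-ene) | CC(C)=CCBr | starting material
8 | racemic ethyl 2-[2,4-dimethoxy-5-(pivaloyloxy)benzoyl]-5-methylhex-4-enoate (one enantiomer drawn) | CCOC(=O)[C@H](CC=C(C)C)C(=O)c1cc(OC(=O)C(C)(C)C)c(OC)cc1OC | intermediate
9 | phloroglucinol (benzene-1,3,5-triol) | Oc1cc(O)cc(O)c1 | starting material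
10 | 2-[2,4-dimethoxy-5-(pivaloyloxy)benzoyl]-5-methylhexa-1,4-dien-1-one (aroylketene) | CC(C)=CCC(=C=O)C(=O)c1cc(OC(=O)C(C)(C)C)c(OC)cc1OC | intermediate (not isolated)
11 | racemic 1-[2,4-dimethoxy-5-(pivaloyloxy)phenyl]-2-(3-methylbut-2-en-1-yl)-3-(2,4,6-trihydroxyphenyl)propane-1,3-dione (one enantiomer drawn) | CC(C)=CC[C@H](C(=O)c1c(O)cc(O)cc1O)C(=O)c1cc(OC(=O)C(C)(C)C)c(OC)cc1OC | intermediate (not isolated)
12 | artoindonesianin R 5'-O-pivalate: 5-[5,7-dihydroxy-3-(3-methylbut-2-en-1-yl)-4-oxo-4H-chromen-2-yl]-2,4-dimethoxyphenyl pivalate | CC(C)(C)C(=O)Oc1cc(-c2oc3cc(O)cc(O)c3c(=O)c2CC=C(C)C)c(OC)cc1OC | intermediate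
13 | artoindonesianin R: 5,7-dihydroxy-2-(5-hydroxy-2,4-dimethoxyphenyl)-3-(3-methylbut-2-en-1-yl)-4H-chromen-4-one | COc1cc(OC)c(-c2oc3cc(O)cc(O)c3c(=O)c2CC=C(C)C)cc1O | target

## Step count and risks

Total: 6 steps. Longest linear sequence: 6 steps (1 → 3 → 4 → 6 → 8 → 12 → 13); 5, 7 and 9 are bought.

**Step 5 (key step).** The most likely failure is loss of the prenyl olefin in the hot, weakly acidic phenolic melt before ring C has aromatised. A neighbouring enol or phenol hydroxyl of 11 can add across the trisubstituted double bond to form a dimethylchroman-type ring, and ene-type processes are also possible. Lesser concerns are transfer of the pivaloyl group to the excess triphenol and partial diversion into the coumarin mode of condensation.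
Fallback: keep the same ring construction but leave the fragile olefin out of the fusion. From 6, alkylation with allyl bromide (K2CO3, acetone) would give racemic ethyl 2-[2,4-dimethoxy-5-(pivaloyloxy)benzoyl]pent-4-enoate F1. Fusion of F1 with 9 under the conditions of step 5 would give 5-(3-allyl-5,7-dihydroxy-4-oxo-4H-chromen-2-yl)-2,4-dimethoxyphenyl pivalate F2, whose monosubstituted olefin is far less prone to cationic or ene chemistry. Cross-metathesis of F2 with 2-methyl-2-butene (second-generation Grubbs catalyst, CH2Cl2, 40 °C) would turn allyl into prenyl and return to the route at 12.

**Step 3.** The risks are Lewis-acid-induced loss of the methyl group ortho to the new ketone (chelation-assisted demethylation), Fries-type migration or cleavage of the pivalate, and self-condensation of 5 through its ketene.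
Fallback: from 4, Vilsmeier–Haack formylation (POCl3, DMF) at the same ring position would give 5-formyl-2,4-dimethoxyphenyl pivalate F3. Pinnick oxidation (NaClO2, NaH2PO4, 2-methyl-2-butene, tert-butanol/water) would give 2,4-dimethoxy-5-(pivaloyloxy)benzoic acid F4. Activation with carbonyldiimidazole and treatment with potassium ethyl malonate, MgCl2 and Et3N (Masamune–Brooks homologation) would return to the route at 6 with no strong Lewis acid used.

**Step 4.** The risks are a second alkylation at carbon, since the mono-prenylated ketoester is still acidic, and O-alkylation of the enolate.
Fallback: from 6, a Tsuji–Trost allylic substitution with methyl prenyl carbonate and catalytic Pd(PPh3)4 in THF without added base would deliver 8 directly. The base is generated only as the electrophile ionises, O-allylation is reversible under these conditions, and the soft nucleophile should attack the less substituted allyl terminus. No new compound arises on this path.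

## Further compounds

F1 | step 5 | racemic ethyl 2-[2,4-dimethoxy-5-(pivaloyloxy)benzoyl]pent-4-enoate (one enantiomer drawn) | CCOC(=O)[C@H](CC=C)C(=O)c1cc(OC(=O)C(C)(C)C)c(OC)cc1OC
F2 | step 5 | 5-(3-allyl-5,7-dihydroxy-4-oxo-4H-chromen-2-yl)-2,4-dimethoxyphenyl pivalate | C=CCc1c(-c2cc(OC(=O)C(C)(C)C)c(OC)cc2OC)oc2cc(O)cc(O)c2c1=O
F3 | step 3 | 5-formyl-2,4-dimethoxyphenyl pivalate | COc1cc(OC)c(OC(=O)C(C)(C)C)cc1C=O
F4 | step 3 | 2,4-dimethoxy-5-(pivaloyloxy)benzoic acid | COc1cc(OC)c(OC(=O)C(C)(C)C)cc1C(O)=O
F0 | step 4 | none | none
A1 | alternative 1 | racemic trans-5,7-bis(methoxymethoxy)-2-[2,4-dimethoxy-5-(methoxymethoxy)phenyl]-3-(3-methylbut-2-en-1-yl)chroman-4-one (one enantiomer drawn) | O=C1[C@@H](CC=C(C)C)[C@H](c2cc(OCOC)c(OC)cc2OC)Oc2cc(OCOC)cc(OCOC)c12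
A2 | alternative 1 | 3,5-bis(methoxymethoxy)-2-(trimethylsilyl)phenyl trifluoromethanesulfonate | COCOc1cc(OCOC)c([Si](C)(C)C)c(OS(=O)(=O)C(F)(F)F)c1
A3 | alternative 1 | (E)-3-[2,4-dimethoxy-5-(methoxymethoxy)phenyl]-2-(3-methylbut-2-en-1-yl)acrylic acid | OC(=O)/C(CC=C(C)C)=C/c1cc(OCOC)c(OC)cc1OC
A4 | alternative 2 | 2-methoxy-5-[5,7-bis(methoxymethoxy)-3-(3-methylbut-2-en-1-yl)-4-oxo-4H-chromen-2-yl]-1,4-benzoquinone | COC1=CC(=O)C(=CC1=O)c1oc2cc(OCOC)cc(OCOC)c2c(=O)c1CC=C(C)C
A5 | alternative 2 | racemic 4-hydroxy-3-methoxy-4-{[5,7-bis(methoxymethoxy)-3-(3-methylbut-2-en-1-yl)-4-oxo-4H-chromen-2-yl]ethynyl}cyclobut-2-en-1-one | COC1=CC(=O)C1(O)C#Cc1oc2cc(OCOC)cc(OCOC)c2c(=O)c1CC=C(C)C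
A6 | alternative 3 | 5,7-bis(methoxymethoxy)-2-[2,4-dimethoxy-5-(methoxymethoxy)phenyl]-4H-chromen-4-one | COCOc1cc(OCOC)c2c(c1)oc(-c1cc(OCOC)c(OC)cc1OC)cc2=O
A7 | alternative 3 | 2-iodo-3,5-bis(methoxymethoxy)phenol | COCOc1cc(O)c(I)c(OCOC)c1
A8 | alternative 3 | 1-ethynyl-2,4-dimethoxy-5-(methoxymethoxy)benzene | C#Cc1cc(OCOC)c(OC)cc1OC
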